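**Plan**

- Locants: ring C1 (sp2, carrying C7H2OBz), C2 (OBz), C3 (OAc), C4 (OH), C5 (OH), C6 (vinyl CH). The enabling feature is the C3–C4 pair of neighbouring cis carbinol carbons in the cyclohexene ring, each trans to the oxygenated carbon on its other side (C2, C5), the pattern left by a pinacol closure of two aldehydes held together by the Z C1=C6 bond.
- Cuts: the three ester C–O bonds, then C3–C4 (both carbons as aldehydes), then C1–C2 and C6–C5 (each from one glycolic Weinreb amide), leaving a propargyl silyl ether as the C7–C1–C6 core.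
- Forward: acetylide acylation joins C5/C4 to C6; hydroalumination–iodination fixes the Z alkene; vinyllithium acylation joins C2/C3 to C1; a C2/C7 acetonide and double oxidation set up the only ring closure, the carbocycle, by C3–C4 bond formation; acetate, benzoates and desilylation finish.
- Stereochemistry: C5 from ruthenium-catalysed transfer hydrogenation, C2 from oxazaborolidine-catalysed reduction, C3 and C4 from the substrate in the pinacol step (cis to each other, trans to O2 and O5). O3 is told from O4 by equatorial-selective tin acylation.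

Key step: step 10

Assumption: in 18 the fused dioxane holds the C2–O bond pseudo-equatorial, which places the C3 hydroxyl equatorial and the C4 hydroxyl axial (trans-diaxial to the C5 silyl ether); step 11 is built on this.

**Route**

Step 1
Reactants: 1 4-methoxybenzyl alcohol; 2 2-chloro-N-methoxy-N-methylacetamide
Product: 3 N-methoxy-2-[(4-methoxybenzyl)oxy]-N-methylacetamide
Conditions: NaH, THF, 0 °C → rt
Reagents that add atoms: none
Why: Williamson ether synthesis, in which the sodium alkoxide of 1 displaces the chloride next to the amide carbonyl by SN2 faster than it attacks the N-methoxy-N-methylamide.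

Step 2
Reactants: 4 tert-butyldimethyl(prop-2-yn-1-yloxy)silane; 3 N-methoxy-2-[(4-methoxybenzyl)oxy]-N-methylacetamide
Product: 6 5-[(tert-butyldimethylsilyl)oxy]-1-[(4-methoxybenzyl)oxy]pent-3-yn-2-one, via lithium acetylide 5 (not isolated)
Conditions: n-BuLi, THF, −78 °C; then 3, −78 → 0 °C
Reagents that add atoms: none
Why: Weinreb ketone synthesis with an alkynyllithium, whose chelated tetrahedral adduct persists until work-up, so the C6–C5 bond is made without a second addition.

Step 3
Reactants: 6 5-[(tert-butyldimethylsilyl)oxy]-1-[(4-methoxybenzyl)oxy]pent-3-yn-2-one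
Product: 7 (2R)-5-[(tert-butyldimethylsilyl)oxy]-1-[(4-methoxybenzyl)oxy]pent-3-yn-2-ol
Conditions: Ru[(S,S)-TsNCH(Ph)CH(Ph)NH](p-cymene) (cat.), i-PrOH, rt
Reagents that add atoms: none
Why: Noyori asymmetric transfer hydrogenation of an alkynyl ketone, in which the alkynyl group takes the place of the aryl group of the usual model, so the (S,S)-catalyst should set C5 as R (the descriptor follows from CH2OPMB outranking the alkynyl carbon).

Step 4
Reactants: 7 (2R)-5-[(tert-butyldimethylsilyl)oxy]-1-[(4-methoxybenzyl)oxy]pent-3-yn-2-ol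
Product: 9 (2R,3Z)-5-[(tert-butyldimethylsilyl)oxy]-4-iodo-1-[(4-methoxybenzyl)oxy]pent-3-en-2-ol, via cyclic alkenylalanate 8 (not isolated)
Conditions: NaAlH2(OCH2CH2OMe)2, THF, 0 °C; then I2, THF, −78 → 0 °C
Reagents that add atoms: iodine, II
Why: Alkoxide-directed trans-hydroalumination of a propargylic alcohol puts hydride on C6 and aluminium on C1 in a five-membered alanate, and iodinolysis with retention leaves iodine on C1 cis to C5, which fixes the Z geometry; the silyl ether on C7 is a poor leaving group at 0 °C, so allene formation should not compete.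

Step 5
Reactants: 9 (2R,3Z)-5-[(tert-butyldimethylsilyl)oxy]-4-iodo-1-[(4-methoxybenzyl)oxy]pent-3-en-2-ol
Product: 10 (2R,3Z)-2-[(tert-butyldiphenylsilyl)oxy]-5-[(tert-butyldimethylsilyl)oxy]-4-iodo-1-[(4-methoxybenzyl)oxy]pent-3-ene
Conditions: TBDPSCl, imidazole, DMAP (cat.), DMF, rt
Reagents that add atoms: tert-butyl(chloro)diphenylsilane, CC(C)(C)[Si](Cl)(c1ccccc1)c1ccccc1
Why: Standard silylation of a secondary allylic alcohol; the bulky, acid-stable silyl group on O5 is chosen to outlast the later acid removal of the primary silyl ether and to resist migration to carbon in the vinyllithium of step 6.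

Step 6
Reactants: 10 (2R,3Z)-2-[(tert-butyldiphenylsilyl)oxy]-5-[(tert-butyldimethylsilyl)oxy]-4-iodo-1-[(4-methoxybenzyl)oxy]pent-3-ene; 3 N-methoxy-2-[(4-methoxybenzyl)oxy]-N-methylacetamide
Product: 12 (3Z,5R)-5-[(tert-butyldiphenylsilyl)oxy]-3-{[(tert-butyldimethylsilyl)oxy]methyl}-1,6-bis[(4-methoxybenzyl)oxy]hex-3-en-2-one, via vinyllithium 11 (not isolated)
Conditions: t-BuLi (2 equiv), Et2O, −78 °C; then 3, −78 → −40 °C
Reagents that add atoms: none
Why: Iodine–lithium exchange proceeds with retention of alkene geometry and the vinyllithium is acylated by the Weinreb amide (Weinreb ketone synthesis), forming the C1–C2 bond with C2 cis to C5.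

Step 7
Reactants: 12 (3Z,5R)-5-[(tert-butyldiphenylsilyl)oxy]-3-{[(tert-butyldimethylsilyl)oxy]methyl}-1,6-bis[(4-methoxybenzyl)oxy]hex-3-en-2-one
Product: 13 (2S,3Z,5R)-5-[(tert-butyldiphenylsilyl)oxy]-3-{[(tert-butyldimethylsilyl)oxy]methyl}-1,6-bis[(4-methoxybenzyl)oxy]hex-3-en-2-ol
Conditions: (S)-2-methyl-CBS-oxazaborolidine, BH3·SMe2, THF, −30 °C
Reagents that add atoms: none
Why: Corey–Bakshi–Shibata reduction of an enone, in which the α-branched alkenyl group acts as the large substituent and CH2OPMB as the small one, so the (S)-catalyst should deliver hydride to the face that gives 2S (C2 of the target numbering) under reagent control.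

Step 8
Reactants: 13 (2S,3Z,5R)-5-[(tert-butyldiphenylsilyl)oxy]-3-{[(tert-butyldimethylsilyl)oxy]methyl}-1,6-bis[(4-methoxybenzyl)oxy]hex-3-en-2-ol
Product: 15 (4S,5Z)-5-{(2R)-2-[(tert-butyldiphenylsilyl)oxy]-3-[(4-methoxybenzyl)oxy]propylidene}-4-{[(4-methoxybenzyl)oxy]methyl}-2,2-dimethyl-1,3-dioxane, via allylic 1,3-diol 14 (not isolated)
Conditions: CSA (cat.), MeOH–CH2Cl2, 0 °C; evaporate; then 2,2-dimethoxypropane, acetone, rt
Reagents that add atoms: 2,2-dimethoxypropane, COC(C)(C)OC
Why: Acid methanolysis removes the primary tert-butyldimethylsilyl ether much faster than the secondary tert-butyldiphenylsilyl ether, and the same acid then drives transacetalisation of the only free diol (O2/O7) to the six-membered acetonide.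

Step 9
Reactants: 15 (4S,5Z)-5-{(2R)-2-[(tert-butyldiphenylsilyl)oxy]-3-[(4-methoxybenzyl)oxy]propylidene}-4-{[(4-methoxybenzyl)oxy]methyl}-2,2-dimethyl-1,3-dioxane
Product: 16 (2R,3Z)-2-[(tert-butyldiphenylsilyl)oxy]-3-[(4S)-4-(hydroxymethyl)-2,2-dimethyl-1,3-dioxan-5-ylidene]propan-1-ol
Conditions: DDQ, CH2Cl2–pH 7 buffer, 0 °C → rt
Reagents that add atoms: none
Why: Oxidative cleavage of both 4-methoxybenzyl ethers by DDQ runs under neutral buffered conditions, so the acetonide stays in place and the silyl group does not move from O5 to the new primary hydroxyl.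

Step 10
Reactants: 16 (2R,3Z)-2-[(tert-butyldiphenylsilyl)oxy]-3-[(4S)-4-(hydroxymethyl)-2,2-dimethyl-1,3-dioxan-5-ylidene]propan-1-ol
Product: 18 (6R,7R,8S,8aS)-6-[(tert-butyldiphenylsilyl)oxy]-2,2-dimethyl-6,7,8,8a-tetrahydro-4H-benzo[d][1,3]dioxine-7,8-diol, via dialdehyde 17 (not isolated)
Conditions: (COCl)2, DMSO, CH2Cl2, −78 °C; i-Pr2NEt, −78 → −40 °C; then cannulated into SmI2 (excess), t-BuOH, THF, −78 °C → rt
Reagents that add atoms: none
Why: Swern oxidation turns both primary alcohols of 16 into aldehydes, and divalent samarium then transfers an electron to a carbonyl of 17 to give a samarium-bound ketyl whose carbon adds to the carbon of the second, samarium-coordinated aldehyde; a second electron transfer and protonation of the cyclic trivalent samarium diolate deliver the diol. The closest known reaction type is the SmI2-mediated intramolecular pinacol coupling of 1,6-dialdehydes to cis-cyclohexane-1,2-diols, including its telescoped Swern–pinacol form on carbohydrate-derived diols. The six-membered carbocycle is closed by the C3–C4 bond in a 6-exo-trig attack of the ketyl carbon on the C=O carbon. C3 and C4 should come out cis to each other because both oxygens bridge one samarium centre in the closing transition state, and each new C–O bond turns away from the alkoxy group on the neighbouring carbon (O2 of the acetonide, O5 of the silyl ether) for dipolar and steric reasons; as O2 and O5 lie on the same face, both demands select the same diastereomer. The step needs ring closure to outrun intermolecular coupling, simple reduction, β-elimination of the α-oxygen groups and base-induced epimerisation or double-bond migration of the α-oxygenated β,γ-unsaturated aldehydes: the Z C1=C6 bond holds the two formyl carbons within bonding distance, the acetal and silyl ether are poor leaving groups, and the dialdehyde is made and consumed below −40 °C without isolation.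

Step 11
Reactants: 18 (6R,7R,8S,8aS)-6-[(tert-butyldiphenylsilyl)oxy]-2,2-dimethyl-6,7,8,8a-tetrahydro-4H-benzo[d][1,3]dioxine-7,8-diol
Product: 20 (6R,7R,8S,8aS)-6-[(tert-butyldiphenylsilyl)oxy]-7-hydroxy-2,2-dimethyl-6,7,8,8a-tetrahydro-4H-benzo[d][1,3]dioxin-8-yl acetate, via stannylene acetal 19 (not isolated)
Conditions: Bu2SnO, toluene, reflux (−H2O); then AcCl, 0 °C
Reagents that add atoms: acetyl chloride, CC(=O)Cl
Why: Stannylene-acetal-mediated monoacylation of a cis-1,2-diol on a six-membered ring goes to the equatorial oxygen, here O3, while O4 is axial and flanked by the tert-butyldiphenylsilyl ether.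

Step 12
Reactants: 20 (6R,7R,8S,8aS)-6-[(tert-butyldiphenylsilyl)oxy]-7-hydroxy-2,2-dimethyl-6,7,8,8a-tetrahydro-4H-benzo[d][1,3]dioxin-8-yl acetate
Product: 21 (6R,7R,8R,8aS)-6-[(tert-butyldiphenylsilyl)oxy]-7-[(tert-butyldimethylsilyl)oxy]-2,2-dimethyl-6,7,8,8a-tetrahydro-4H-benzo[d][1,3]dioxin-8-yl acetate
Conditions: TBSOTf, 2,6-lutidine, CH2Cl2, −78 → 0 °C
Reagents that add atoms: tert-butyldimethylsilyl trifluoromethanesulfonate, CC(C)(C)[Si](C)(C)OS(=O)(=O)C(F)(F)F
Why: The silyl triflate silylates the hindered axial C4 hydroxyl under weakly basic conditions, which blocks acetyl migration from O3 and masks O4 for the benzoylation.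

Step 13
Reactants: 21 (6R,7R,8R,8aS)-6-[(tert-butyldiphenylsilyl)oxy]-7-[(tert-butyldimethylsilyl)oxy]-2,2-dimethyl-6,7,8,8a-tetrahydro-4H-benzo[d][1,3]dioxin-8-yl acetate
Product: 22 (1R,2S,5R,6R)-5-[(tert-butyldiphenylsilyl)oxy]-6-[(tert-butyldimethylsilyl)oxy]-2-hydroxy-3-(hydroxymethyl)cyclohex-3-en-1-yl acetate
Conditions: PPTS, MeOH, rt
Reagents that add atoms: none
Why: Acid-catalysed transketalisation to methanol opens the 1,3-dioxane acetonide, while the two secondary silyl ethers and the acetate are inert to this weak acid.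

Step 14
Reactants: 22 (1R,2S,5R,6R)-5-[(tert-butyldiphenylsilyl)oxy]-6-[(tert-butyldimethylsilyl)oxy]-2-hydroxy-3-(hydroxymethyl)cyclohex-3-en-1-yl acetate
Product: 23 [(3R,4R,5R,6S)-5-acetoxy-6-(benzoyloxy)-3-[(tert-butyldiphenylsilyl)oxy]-4-[(tert-butyldimethylsilyl)oxy]cyclohex-1-en-1-yl]methyl benzoate
Conditions: BzCl, pyridine, DMAP (cat.), CH2Cl2, 0 °C → rt
Reagents that add atoms: benzoyl chloride, O=C(Cl)c1ccccc1
Why: Nucleophile-catalysed acylation of the only two free hydroxyls (O7 primary allylic, O2 secondary allylic) by the acid chloride, fast enough at 0 °C to precede acetyl migration from O3 to O2.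

Step 15
Reactants: 23 [(3R,4R,5R,6S)-5-acetoxy-6-(benzoyloxy)-3-[(tert-butyldiphenylsilyl)oxy]-4-[(tert-butyldimethylsilyl)oxy]cyclohex-1-en-1-yl]methyl benzoate
Product: 24 [(3R,4S,5S,6S)-5-acetoxy-6-(benzoyloxy)-3,4-dihydroxycyclohex-1-en-1-yl]methyl benzoate
Conditions: HF·pyridine, pyridine, THF, 0 °C → rt
Reagents that add atoms: none
Why: Fluoride cleaves both Si–O bonds under mildly acidic, non-basic conditions, so the three esters should neither hydrolyse nor migrate onto the freed C4 and C5 hydroxyls.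

**Compound list**

1 | 4-methoxybenzyl alcohol | COc1ccc(CO)cc1 | starting material
2 | 2-chloro-N-methoxy-N-methylacetamide | CON(C)C(=O)CCl | starting material
3 | N-methoxy-2-[(4-methoxybenzyl)oxy]-N-methylacetamide | CON(C)C(=O)COCc1ccc(OC)cc1 | intermediate
4 | tert-butyldimethyl(prop-2-yn-1-yloxy)silane | C#CCO[Si](C)(C)C(C)(C)C | starting material
5 | {3-[(tert-butyldimethylsilyl)oxy]prop-1-yn-1-yl}lithium | [Li]C#CCO[Si](C)(C)C(C)(C)C | intermediate
6 | 5-[(tert-butyldimethylsilyl)oxy]-1-[(4-methoxybenzyl)oxy]pent-3-yn-2-one | COc1ccc(COCC(=O)C#CCO[Si](C)(C)C(C)(C)C)cc1 | intermediate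
7 | (2R)-5-[(tert-butyldimethylsilyl)oxy]-1-[(4-methoxybenzyl)oxy]pent-3-yn-2-ol | COc1ccc(COC[C@H](O)C#CCO[Si](C)(C)C(C)(C)C)cc1 | intermediate
8 | sodium alkenylalanate: five-membered 2,5-dihydro-1,2-oxaaluminol-2-uide from the C5 alkoxide of 7, Al on C1 carrying two 2-methoxyethoxy groups | [Na+].COCCO[Al-]1(OCCOC)O[C@@H](COCc2ccc(OC)cc2)C=C1CO[Si](C)(C)C(C)(C)C | intermediate
9 | (2R,3Z)-5-[(tert-butyldimethylsilyl)oxy]-4-iodo-1-[(4-methoxybenzyl)oxy]pent-3-en-2-ol | COc1ccc(COC[C@H](O)/C=C(\I)CO[Si](C)(C)C(C)(C)C)cc1 | intermediate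
10 | (2R,3Z)-2-[(tert-butyldiphenylsilyl)oxy]-5-[(tert-butyldimethylsilyl)oxy]-4-iodo-1-[(4-methoxybenzyl)oxy]pent-3-ene | COc1ccc(COC[C@H](O[Si](c2ccccc2)(c2ccccc2)C(C)(C)C)/C=C(\I)CO[Si](C)(C)C(C)(C)C)cc1 | intermediate
11 | vinyllithium from 10 (Li in place of I, geometry retained) | COc1ccc(COC[C@H](O[Si](c2ccccc2)(c2ccccc2)C(C)(C)C)/C=C(\[Li])CO[Si](C)(C)C(C)(C)C)cc1 | intermediate
12 | (3Z,5R)-5-[(tert-butyldiphenylsilyl)oxy]-3-{[(tert-butyldimethylsilyl)oxy]methyl}-1,6-bis[(4-methoxybenzyl)oxy]hex-3-en-2-one | COc1ccc(COCC(=O)/C(CO[Si](C)(C)C(C)(C)C)=C\[C@H](COCc2ccc(OC)cc2)O[Si](c2ccccc2)(c2ccccc2)C(C)(C)C)cc1 | intermediate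
13 | (2S,3Z,5R)-5-[(tert-butyldiphenylsilyl)oxy]-3-{[(tert-butyldimethylsilyl)oxy]methyl}-1,6-bis[(4-methoxybenzyl)oxy]hex-3-en-2-ol | COc1ccc(COC[C@@H](O)/C(CO[Si](C)(C)C(C)(C)C)=C\[C@H](COCc2ccc(OC)cc2)O[Si](c2ccccc2)(c2ccccc2)C(C)(C)C)cc1 | intermediate
14 | (2S,3Z,5R)-5-[(tert-butyldiphenylsilyl)oxy]-3-(hydroxymethyl)-1,6-bis[(4-methoxybenzyl)oxy]hex-3-en-2-ol | COc1ccc(COC[C@@H](O)/C(CO)=C\[C@H](COCc2ccc(OC)cc2)O[Si](c2ccccc2)(c2ccccc2)C(C)(C)C)cc1 | intermediate
15 | (4S,5Z)-5-{(2R)-2-[(tert-butyldiphenylsilyl)oxy]-3-[(4-methoxybenzyl)oxy]propylidene}-4-{[(4-methoxybenzyl)oxy]methyl}-2,2-dimethyl-1,3-dioxane | COc1ccc(COC[C@H]2OC(C)(C)OC/C2=C/[C@H](COCc3ccc(OC)cc3)O[Si](c3ccccc3)(c3ccccc3)C(C)(C)C)cc1 | intermediate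
16 | (2R,3Z)-2-[(tert-butyldiphenylsilyl)oxy]-3-[(4S)-4-(hydroxymethyl)-2,2-dimethyl-1,3-dioxan-5-ylidene]propan-1-ol | OC[C@H]1OC(C)(C)OC/C1=C/[C@H](CO)O[Si](c2ccccc2)(c2ccccc2)C(C)(C)C | intermediate
17 | (4S,5Z)-5-{(2R)-2-[(tert-butyldiphenylsilyl)oxy]-3-oxopropylidene}-2,2-dimethyl-1,3-dioxane-4-carbaldehyde | O=C[C@H]1OC(C)(C)OC/C1=C/[C@@H](O[Si](c2ccccc2)(c2ccccc2)C(C)(C)C)C=O | intermediate
18 | (6R,7R,8S,8aS)-6-[(tert-butyldiphenylsilyl)oxy]-2,2-dimethyl-6,7,8,8a-tetrahydro-4H-benzo[d][1,3]dioxine-7,8-diol | O[C@H]1[C@@H](O)[C@H](O[Si](c2ccccc2)(c2ccccc2)C(C)(C)C)C=C2COC(C)(C)O[C@H]12 | intermediate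
19 | dibutylstannylene acetal of 18 across O3 and O4 (2,2-dibutyl-1,3,2-dioxastannolane) | CCCC[Sn]1(CCCC)O[C@H]2[C@@H](O1)[C@H](O[Si](c3ccccc3)(c3ccccc3)C(C)(C)C)C=C3COC(C)(C)O[C@H]23 | intermediate
20 | (6R,7R,8S,8aS)-6-[(tert-butyldiphenylsilyl)oxy]-7-hydroxy-2,2-dimethyl-6,7,8,8a-tetrahydro-4H-benzo[d][1,3]dioxin-8-yl acetate | CC(=O)O[C@H]1[C@@H](O)[C@H](O[Si](c2ccccc2)(c2ccccc2)C(C)(C)C)C=C2COC(C)(C)O[C@H]12 | intermediate
21 | (6R,7R,8R,8aS)-6-[(tert-butyldiphenylsilyl)oxy]-7-[(tert-butyldimethylsilyl)oxy]-2,2-dimethyl-6,7,8,8a-tetrahydro-4H-benzo[d][1,3]dioxin-8-yl acetate | CC(=O)O[C@H]1[C@@H](O[Si](C)(C)C(C)(C)C)[C@H](O[Si](c2ccccc2)(c2ccccc2)C(C)(C)C)C=C2COC(C)(C)O[C@H]12 | intermediate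
22 | (1R,2S,5R,6R)-5-[(tert-butyldiphenylsilyl)oxy]-6-[(tert-butyldimethylsilyl)oxy]-2-hydroxy-3-(hydroxymethyl)cyclohex-3-en-1-yl acetate | CC(=O)O[C@H]1[C@@H](O[Si](C)(C)C(C)(C)C)[C@H](O[Si](c2ccccc2)(c2ccccc2)C(C)(C)C)C=C(CO)[C@@H]1O | intermediate
23 | [(3R,4R,5R,6S)-5-acetoxy-6-(benzoyloxy)-3-[(tert-butyldiphenylsilyl)oxy]-4-[(tert-butyldimethylsilyl)oxy]cyclohex-1-en-1-yl]methyl benzoate | CC(=O)O[C@H]1[C@@H](O[Si](C)(C)C(C)(C)C)[C@H](O[Si](c2ccccc2)(c2ccccc2)C(C)(C)C)C=C(COC(=O)c2ccccc2)[C@@H]1OC(=O)c1ccccc1 | intermediate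
24 | [(3R,4S,5S,6S)-5-acetoxy-6-(benzoyloxy)-3,4-dihydroxycyclohex-1-en-1-yl]methyl benzoate | CC(=O)O[C@H]1[C@@H](O)[C@H](O)C=C(COC(=O)c2ccccc2)[C@@H]1OC(=O)c1ccccc1 | target

**Count and risks**

Total step count: 15. Longest linear sequence: 15 steps (from 1 or 2 to 24, since 3 enters at step 2; 14 steps counted from 4).

Steps most likely to fail:

1. Step 10. The amine base of the oxidation may epimerise C2 or C5 or move the double bond into conjugation before reduction, and the ketyls may expel the neighbouring alkoxy groups or be reduced to alcohols instead of coupling. Fallback: setting out from 16, the diol would be oxidised without base by Dess–Martin periodinane buffered with NaHCO3 in CH2Cl2 at 0 °C. Crude 17 would then be closed with [V2Cl3(THF)6]2[Zn2Cl6] (made from VCl3(THF)3 and Zn) in CH2Cl2 at rt. This is an inner-sphere pinacol coupling in which both carbonyl oxygens sit on the metal, known to give cis-diols from dialdehydes, and this less reducing reagent should not cleave the α-oxygen groups. The same C3–C4 bond is formed and the route is rejoined at 18; no compound outside the list is made (F0).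

2. Step 11. Discrimination between O3 and O4 may be poor, or acylation may go to O4 if the ring prefers the other half-chair, in which O3 is axial. Fallback: setting out from 18, exchange with trimethyl orthoacetate and catalytic CSA in CH2Cl2 should give the cyclic methyl orthoacetate F1. Brief opening with dilute aqueous acetic acid at 0 °C leaves the acetyl group on the axial oxygen, the opposite regiochemistry to tin acylation. Whichever half-chair is populated, one of the two methods should therefore lead to the C3 acetate, and the route is rejoined at 20.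

3. Step 6. The vinyllithium may decay before acylation, by shift of the cis-disposed silyl group from O5 to C1 or by loss of the C7 silyloxide to an allene, and the amide may be enolised instead of attacked. Fallback: setting out from 10 and 3, the amide would be reduced with i-Bu2AlH (THF, −78 °C) to 2-[(4-methoxybenzyl)oxy]acetaldehyde F2. Nozaki–Hiyama–Kishi coupling of 10 with F2 (CrCl2, catalytic NiCl2, DMSO, rt) forms the C1–C2 bond without a carbanion and should give the allylic alcohol as both C2 epimers F3. Dess–Martin oxidation of F3 returns to 12, after which step 7 sets C2.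

Further compounds
F0 | step 10 | none | none
F1 | step 11 | cyclic methyl orthoacetate of 18 across O3 and O4 (2-methoxy-2-methyl-1,3-dioxolane, both configurations at the orthoester carbon) | COC1(C)O[C@H]2[C@@H](O1)[C@H](O[Si](c3ccccc3)(c3ccccc3)C(C)(C)C)C=C3COC(C)(C)O[C@H]23
F2 | step 6 | 2-[(4-methoxybenzyl)oxy]acetaldehyde | COc1ccc(COCC=O)cc1
F3 | step 6 | (3Z,5R)-5-[(tert-butyldiphenylsilyl)oxy]-3-{[(tert-butyldimethylsilyl)oxy]methyl}-1,6-bis[(4-methoxybenzyl)oxy]hex-3-en-2-ol, both C2 epimers | COc1ccc(COCC(O)/C(CO[Si](C)(C)C(C)(C)C)=C\[C@H](COCc2ccc(OC)cc2)O[Si](c2ccccc2)(c2ccccc2)C(C)(C)C)cc1
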